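Compound numbers are those used in the steps and in the list after them. Ring and chain positions carry labdane numbers (ring A: C1–C5, C10; ring B: C5–C10; side chain C11–C16); α means the face opposite to the C10 methyl group.

## Analysis of the target

The target is a labdane: a trans-fused decalin whose C9 carries a two-carbon tether (C11–C12) to the α-carbon C13 of a but-2-en-4-olide (C13=C14, C15 as the O-bound CH2, C16 as the lactone carbonyl). It has five stereocentres, all on ring B: C5 (α-H) and C10 (β-methyl) define the trans fusion, C6 carries an equatorial α-acetoxy group, C8 an equatorial α-methyl group, and C9 an axial α-hydroxyl with the side chain equatorial and β. Every ring B heteroatom therefore lies on the face opposite to the C10 methyl group, and C8–C9–C10 form a congested run of a tertiary carbon, a fully substituted carbinol and a quaternary carbon. The sensitive groups are the tertiary C9 alcohol (ionisation next to quaternary C10 invites dehydration or a 1,2-methyl shift), the acetate (base, nucleophiles) and the butenolide (base, hydride, dissolving metal, conjugate addition); they dictate the order of the late steps. Three things make the synthesis hard. The quaternary C10 must be set in absolute terms and all other centres relayed from it. The equatorial C6 oxygen cannot come from a hydride, because the β face of C6 is closed by the syn-axial C4 and C10 methyl groups. A carbon nucleophile would add to a C9 ketone from the α face and give the wrong carbinol. The route rests on one structural observation: ring B has oxygen at C6 and C9 (para) and methyl groups at C8 and C10 (flanking C9), which is the pattern of 2,6-dimethyl-1,4-benzoquinone, and ring A (C1–C4, with the gem-dimethyl C4) is a four-carbon diene that can be laid across the C5=C10 bond of that quinone.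

## Retrosynthetic reasoning

**C12–C13.** The butenolide of 20 survives neither hydride, dissolving metal, ylides nor strong base, so it is attached last and intact. Cutting C12–C13 gives bromobutenolide 18 and a C12 nucleophile, the alkylborane 19, which forms by hydroboration of the vinyl carbinol 17. Cutting C9–C11 instead would mean carbon addition to a C9 ketone, which would come from the α face. The forward step must couple a primary alkylborane with a base-sensitive vinyl bromide in the presence of an acetate and a free tertiary alcohol.

**Acetate and C11–C12.** 17 is the mono-acetate of diol 16; the tertiary C9 hydroxyl is too hindered to compete. 16 is cut between C11 and C12 to the spiro-epoxide 15 and a one-carbon unit. Opening at the CH2 terminus leaves the C9–O bond, and so the C9 configuration, untouched.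

**C9–O.** 15 comes from the exocyclic alkene 14 by oxygen transfer to the α face. The C9 configuration is thus reduced to a facial choice on a 1,1-disubstituted alkene whose β face is screened by the C10 methyl group. The bias that would misdirect a carbon nucleophile at a ketone now works in the right direction.

**C6–H and C9=C11.** 14 is the thermodynamic reduction product of ketone 13. 13 derives from dione 10 by methylenation at C9, but C6 is the more accessible carbonyl of 10. It is therefore taken out of play as alcohol 11, carried through the olefination as 12, and restored by oxidation. This redox detour costs steps. It buys clean chemoselection between the two ring B carbonyls and the equatorial alcohol that hydride cannot give.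

**C5–H and C8–H.** C5 and C8 of 10 are each α to a carbonyl, so 10 is the equilibrium partner of the cis-fused dione 9. The trans ring fusion and the equatorial C8 methyl group are set under thermodynamic control relative to C10 and need no earlier control.

**C2–O and the ring hydrogens.** 9 is alkene 8 after hydrogenation, 8 is enol triflate 7 after reductive C–O cleavage, 7 is silyl enol ether 6 after exchange at oxygen, and 6 is adduct 5 with its ene-dione saturated. The C2 oxygen serves only to activate and orient the diene. It is removed through the enol derivative because that keeps C2 distinct from C6 and C9 at every stage; hydrolysis to a triketone would discard the distinction.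

**C1–C10 and C4–C5 (key).** 5 is cut across ring A into quinone 4 and diene 3. The cut removes ring A, the quaternary centre and both ring B oxygens in one step and leads to an achiral, symmetrical, commercial dienophile. The forward reaction must join the CH2 terminus of 3 to the methyl-bearing quinone carbon and select one face of the quinone; the ring fusion it produces is cis and is corrected later.

**O–Si.** 3 is the silyl ether of the kinetic dienolate 2 of mesityl oxide 1.

## Alternatives that were turned down

**Alternative 1:** Cation–olefin bicyclisation ended by a vinylsilane.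
- Disconnection: C4–C5 and C9–C10, back to the acyclic (3Z,7E)-trienyl vinylsilane A2.
- Forward key step: a chiral Brønsted acid (a Lewis-acid-activated binaphthol) protonates the terminal C3=C4 alkene; C5 and then the silicon-bearing C9 attack through a chair–chair array, and the β-silyl cation at C8 loses silicon to give the Δ8 alkene of A1 (13,14,15,16-tetranorlabd-8-en-12-yl pivalate).
- For: both rings, the trans fusion, the gem-dimethyl group and the quaternary C10 arise in one step. Ring A never carries an oxygen to be removed and C5 needs no epimerisation. On these points it is stronger than the chosen route.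
- Against: A1 has no oxygen at C6, a homoallylic position that the Δ8 alkene does not activate (allylic oxidation goes to C7 or C11). The tetrasubstituted C8=C9 alkene must then be hydrated in an anti sense (8β-H, 9α-OH), which neither hydroboration nor hydride opening of an epoxide at a fully substituted carbon provides. A2 needs a geometrically pure tetrasubstituted vinylsilane, and proton-initiated enantioselective cyclisations of non-aromatic polyenes usually require a stoichiometric chiral acid.
- Comparison: the quinone route pays for its cis adduct with an epimerisation and three steps to delete the C2 oxygen, but it delivers C6 and C9 already oxidised, which is where A1 is weakest.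

**Alternative 2:** Acid-mediated lactonisation across C8=C9.
- Disconnection: the C9–O and C8–H bonds, back to the Δ8 acid A4.
- Forward key step: a strong acid protonates C8, and the C16 carboxyl group, tethered through C11–C13, captures the C9 cation on the α face to give the spiro δ-lactone A3.
- For: C9–O and C8–H are made in one operation with intramolecular oxygen delivery, and C11–C13 and C16 are already in place. In setting C8 and C9 together it is more direct than the ketone–alkene–epoxide sequence used here.
- Against: it does not build the decalin; A4, with its C6 oxygen, Δ8 alkene and four-carbon acid, must first be made by another ring construction. The C9 cation sits next to quaternary C10, the classic setting for a 1,2-methyl shift or proton loss to a Δ9(11) or Δ7 alkene. The tether is attached at C9 itself and gives no facial bias. The C6 acetate must survive strong acid. A3 still needs C14 and C15 added at C13 and a translactonisation, at least four more steps.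
- Comparison: the chosen route never generates a cation at C9 and sets C8 by enolate equilibration, slower at that point but not exposed to skeletal rearrangement.

**Alternative 3:** Photooxygenation of a ring B diene.
- Disconnection: C6–O and C9–O, back to the homoannular 6,8-diene A6.
- Forward key step: excited-state oxygen adds [4+2] across C6=C7–C8=C9 from the α face, away from the C10 methyl group, to give the 6α,9α-endoperoxide A5.
- For: both ring B oxygens arrive at once with the correct α configuration, and the diene is locked s-cis. The equatorial 6α-oxygen, which costs the chosen route an oxidation and a dissolving-metal reduction, comes for free. On that point it is clearly stronger.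
- Against: A6 presupposes the decalin and the side chain, in practice something like A1 followed by allylic oxidation and dehydration. The ene reaction at the tetrasubstituted C8=C9 alkene competes with cycloaddition. After O–O cleavage the C7=C8 alkene must take hydrogen on the β face to give the 8α-methyl group; that face carries the C10 methyl group and is opposite to both hydroxyls, so neither steric nor hydroxyl-directed hydrogenation gives the needed epimer.
- Comparison: the chosen route fixes C8 under thermodynamic control next to the C9 ketone and draws both oxygens from the quinone, at the cost of a redox adjustment at C6.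

Key step: step 2

Assumption: the (R)-diphenylprolinol-derived oxazaborolidinium cation is taken to expose the quinone face that leads to the 10S adduct 5. Both antipodes of the amino alcohol are commercial, so the mirror-image catalyst is substituted if correlation shows the opposite sense.

## Route

Step 1
Reactants: 1 mesityl oxide (4-methylpent-3-en-2-one)
Product: 3 2-(tert-butyldimethylsilyloxy)-4-methylpenta-1,3-diene, via lithium 4-methylpenta-1,3-dien-2-olate 2 (not isolated)
Conditions: LiN(i-Pr)2, THF, −78 °C; then t-BuMe2SiCl, DMPU, −78 °C → rt
Reagents that add atoms: tert-butyldimethylsilyl chloride, CC(C)(C)[Si](C)(C)Cl; lithium diisopropylamide, CC(C)N([Li])C(C)C (supplies the lithium of 2 only)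
Why: Kinetic deprotonation of the enone by the hindered amide takes place at the α′-methyl group, and O-silylation of the cross-conjugated dienolate 2 gives the 2-silyloxydiene (silyl enol ether formation); the low temperature suppresses the γ-deprotonation that would lead to the linear dienol ether.

Step 2
Reactants: 3 2-(tert-butyldimethylsilyloxy)-4-methylpenta-1,3-diene; 4 2,6-dimethyl-1,4-benzoquinone
Product: 5 cis-fused adduct 2-(tert-butyldimethylsilyloxy)-4,4,8,10-tetramethyl-1,4,5,10-tetrahydronaphthalene-6,9-dione (labdane numbering; 5β-H, 10β-CH3)
Conditions: (R)-tetrahydro-1-(2-methylphenyl)-3,3-diphenyl-1H,3H-pyrrolo[1,2-c][1,3,2]oxazaborole·HN(SO2CF3)2 (20 mol %), CH2Cl2, −78 → −40 °C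
Reagents that add atoms: none
Why: The protonated oxazaborolidine binds the C6 carbonyl of 4, the only one flanked by two C–H groups, which activates the C5=C10 enone and makes C10 its electrophilic β-carbon. The CH2 terminus of 3, the nucleophilic end of the silyl dienol ether, bonds first to C10 and the dimethyl-bearing terminus then closes onto C5; this is a strongly asynchronous [4+2] (at the limit a Mukaiyama–Michael addition followed by collapse of the siloxyallyl cation onto the boron enolate), the known reaction type being the cationic oxazaborolidine-catalysed Diels–Alder reaction of quinones with 2-silyloxydienes. Ring A is closed as a six-membered carbocycle by intermolecular suprafacial addition across one quinone double bond, so the ring fusion is cis. C10 is set by the catalyst, whose aryl group covers one face of the bound double bond, and C5 follows from C10 through the suprafacial geometry. The step needs regioselectivity, which is secured three ways: coordination at C6 rather than at the methyl-flanked C9 carbonyl, the polarity of the diene, and sterics, since the reverse orientation would join the CMe2 terminus to the methyl-bearing carbon. Site selectivity is not at issue because the two quinone double bonds are related by symmetry, and endo/exo selectivity is irrelevant because neither diene terminus is stereogenic. The reaction should be slow, because the Z-methyl group of 3 disfavours the s-cis conformer; hence the higher temperature and loading than for unhindered dienes.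

Step 3
Reactants: 5 cis-fused adduct
Product: 6 cis-fused 2-(tert-butyldimethylsilyloxy)-4,4,8α,10β-tetramethyl-1,4,5,7,8,10-hexahydronaphthalene-6,9-dione (5β-H; C7–C8 saturated; drawn as the 8α-methyl epimer)
Conditions: H2 (1 atm), Pd/C, EtOAc, 0 °C → rt
Reagents that add atoms: none
Why: Heterogeneous hydrogenation should reduce the electron-poor ene-dione C7=C8 much faster than the trisubstituted silyl enol ether next to quaternary C4, and removing the Michael acceptor first keeps the enolate chemistry of step 4 clean; hydrogen is expected on the convex β face, but C8 is not relied upon because it is equilibrated in step 7.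

Step 4
Reactants: 6 cis-fused silyl enol ether dione
Product: 7 cis-fused 4,4,8α,10β-tetramethyl-6,9-dioxo-1,4,5,6,7,8,9,10-octahydronaphthalen-2-yl trifluoromethanesulfonate (5β-H)
Conditions: CsF, PhN(SO2CF3)2, DME, rt
Reagents that add atoms: N-phenylbis(trifluoromethanesulfonimide), O=S(=O)(N(c1ccccc1)S(=O)(=O)C(F)(F)F)C(F)(F)F
Why: Fluoride cleaves the Si–O bond and the cesium enolate is O-sulfonylated by the triflimide (direct exchange of a silyl enol ether for an enol triflate), so C2 stays distinct from C6 and C9 without a third ketone ever being freed; a Δ1 regioisomer from enolate equilibration would converge in steps 5 and 6, and any epimerisation at C5 or C8 is harmless before step 7.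

Step 5
Reactants: 7 cis-fused enol triflate
Product: 8 cis-fused 4,4,8α,10β-tetramethyl-1,4,5,7,8,10-hexahydronaphthalene-6,9-dione (5β-H; C2=C3 alkene)
Conditions: Pd(OAc)2 (5 mol %), PPh3, Et3N, HCO2H, DMF, 60 °C
Reagents that add atoms: none
Why: Zerovalent palladium inserts into the C–OTf bond, formate exchanges for triflate, loses CO2 and the vinylpalladium hydride eliminates the alkene (palladium-catalysed formate reduction of an enol triflate); the two ketones are inert.

Step 6
Reactants: 8 cis-fused alkene dione
Product: 9 cis-fused 4,4,8α,10β-tetramethyldecalin-6,9-dione (5β-H)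
Conditions: H2 (1 atm), Pd/C, EtOAc, rt
Reagents that add atoms: none
Why: Catalytic hydrogenation of the cis-disubstituted C2=C3 alkene; no stereocentre is created.

Step 7
Reactants: 9 cis-fused dione
Product: 10 11,12,13,14,15,16-hexanorlabdane-6,9-dione (trans-fused; 5α-H, 8α-CH3, 10β-CH3)
Conditions: NaOMe (cat.), MeOH, rt → 40 °C
Reagents that add atoms: none
Why: Methoxide enolises C6 towards C5 and C9 towards C8 reversibly (thermodynamic epimerisation); the trans-decalin avoids the extra gauche interactions of either cis conformer and an 8β-methyl group would be syn-axial to the C10 methyl group, so the 5α-H, 8α-methyl isomer is the expected sink.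

Step 8
Reactants: 10 trans-fused dione
Product: 11 6β-hydroxy-11,12,13,14,15,16-hexanorlabdan-9-one
Conditions: LiBH(s-Bu)3 (1.1 equiv), THF, −78 °C; then H2O
Reagents that add atoms: none
Why: The bulky borohydride can reach C6 from the open α face but is kept from C9 by quaternary C10 on one side and the C8 methyl group on the other (chemoselective hydride reduction); the axial 6β-alcohol results, and its configuration is immaterial because the alcohol only shields C6 during the olefination and is reoxidised in step 10.

Step 9
Reactants: 11 6β-hydroxy ketone
Product: 12 12,13,14,15,16-pentanorlabd-9(11)-en-6β-ol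
Conditions: Ph3PCH3Br, KOt-Bu (excess), toluene, 90 °C
Reagents that add atoms: methyltriphenylphosphonium bromide, C[P+](c1ccccc1)(c1ccccc1)c1ccccc1.[Br-]
Why: Wittig methylenation under the hot alkoxide conditions used for hindered ketones converts the only remaining carbonyl; excess ylide tolerates the alkoxide, and C8, which can epimerise through the enolate, stays in its equatorial 8α arrangement before it is locked by loss of the carbonyl.

Step 10
Reactants: 12 6β-hydroxy alkene
Product: 13 12,13,14,15,16-pentanorlabd-9(11)-en-6-one
Conditions: Dess–Martin periodinane, CH2Cl2, rt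
Reagents that add atoms: none
Why: Dess–Martin oxidation of the strained axial secondary alcohol back to the ketone; the isolated alkene is untouched.

Step 11
Reactants: 13 6-keto alkene
Product: 14 12,13,14,15,16-pentanorlabd-9(11)-en-6α-ol
Conditions: Li, NH3(l), THF, t-BuOH, −78 → −33 °C; then NH4Cl
Reagents that add atoms: none
Why: Dissolving-metal reduction proceeds through a ketyl and carbanion that are protonated to the more stable epimer, so the equatorial 6α-alcohol should form where a hydride, forced onto the α face by the syn-axial C4 and C10 methyl groups, gives the 6β-alcohol; the isolated 1,1-disubstituted alkene is not reduced.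

Step 12
Reactants: 14 6α-hydroxy alkene
Product: 15 9α,11-epoxy-12,13,14,15,16-pentanorlabdan-6α-ol
Conditions: mCPBA, NaHCO3, CH2Cl2, 0 °C
Reagents that add atoms: meta-chloroperoxybenzoic acid, OOC(=O)c1cccc(Cl)c1
Why: In this Prilezhaev epoxidation the peracid should approach the exocyclic alkene from the α face, because the β face is covered by the axial C10 methyl group on the neighbouring carbon; oxygen becomes axial (9α) and C11 equatorial. The equatorial 6α-hydroxyl cannot reach the alkene to direct the reagent, and bicarbonate prevents acid-promoted rearrangement of the epoxide.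

Step 13
Reactants: 15 spiro-epoxide
Product: 16 13,14,15,16-tetranorlabd-11-ene-6α,9α-diol
Conditions: Me3S+ I−, n-BuLi (excess of both), THF, −10 °C → rt
Reagents that add atoms: trimethylsulfonium iodide, C[S+](C)C.[I-]
Why: The sulfonium ylide opens the epoxide at its CH2 terminus (SN2 at C11); the γ-alkoxy sulfonium salt is then deprotonated at an S-methyl group and undergoes α′,β-elimination of dimethyl sulfide (one-carbon homologation of an epoxide to an allylic alcohol). C9 is not touched, so its configuration is retained.

Step 14
Reactants: 16 diol
Product: 17 9α-hydroxy-13,14,15,16-tetranorlabd-11-en-6α-yl acetate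
Conditions: Ac2O, pyridine, DMAP (cat.), CH2Cl2, rt
Reagents that add atoms: acetic anhydride, CC(=O)OC(C)=O
Why: DMAP-catalysed acylation takes the secondary equatorial 6α-hydroxyl; the tertiary axial C9 hydroxyl next to a quaternary carbon does not react under these conditions.

Step 15
Reactants: 17 vinyl carbinol acetate; 18 3-bromofuran-2(5H)-one
Product: 20 6α-acetoxy-9α-hydroxylabd-13-en-16,15-olide (8α-CH3; the target), via B-alkyl-9-borabicyclo[3.3.1]nonane 19 (not isolated)
Conditions: 9-BBN-H dimer (excess), THF, 0 °C → rt; then 18, PdCl2(dppf), AsPh3, aq. K3PO4, DMF, rt
Reagents that add atoms: 9-borabicyclo[3.3.1]nonane, B1C2CCCC1CCC2 (boron in 19 only; to 20 it contributes one hydrogen at C11)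
Why: 9-BBN adds to the vinyl group with boron at terminal C12 (anti-Markovnikov hydroboration), and the borane 19 transfers its primary alkyl group to palladium after oxidative addition of 18 (B-alkyl Suzuki–Miyaura coupling, as used for α-halo enones). The dppf and AsPh3 ligands favour reductive elimination over β-hydride elimination, and phosphate at room temperature should spare the acetate and the butenolide.

## Compound list

1 | mesityl oxide (4-methylpent-3-en-2-one) | CC(C)=CC(C)=O | starting material
2 | lithium 4-methylpenta-1,3-dien-2-olate | [Li+].[O-]C(=C)C=C(C)C | intermediate (not isolated)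
3 | 2-(tert-butyldimethylsilyloxy)-4-methylpenta-1,3-diene | C=C(O[Si](C)(C)C(C)(C)C)C=C(C)C | intermediate
4 | 2,6-dimethyl-1,4-benzoquinone | CC1=CC(=O)C=C(C)C1=O | starting material
5 | cis-fused adduct, 2-(tert-butyldimethylsilyloxy)-4,4,8,10-tetramethyl-1,4,5,10-tetrahydronaphthalene-6,9-dione (5β-H, 10β-CH3) | O=C1C=C(C)C(=O)[C@@]2(C)CC(O[Si](C)(C)C(C)(C)C)=CC(C)(C)[C@@H]12 | intermediate
6 | cis-fused 2-(tert-butyldimethylsilyloxy)-4,4,8α,10β-tetramethyl-1,4,5,7,8,10-hexahydronaphthalene-6,9-dione (5β-H) | O=C1C[C@@H](C)C(=O)[C@@]2(C)CC(O[Si](C)(C)C(C)(C)C)=CC(C)(C)[C@@H]12 | intermediate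
7 | cis-fused 4,4,8α,10β-tetramethyl-6,9-dioxo-octahydronaphthalen-2-yl trifluoromethanesulfonate (5β-H, C2=C3) | O=C1C[C@@H](C)C(=O)[C@@]2(C)CC(OS(=O)(=O)C(F)(F)F)=CC(C)(C)[C@@H]12 | intermediate
8 | cis-fused 4,4,8α,10β-tetramethyl-1,4,5,7,8,10-hexahydronaphthalene-6,9-dione (5β-H, C2=C3) | O=C1C[C@@H](C)C(=O)[C@@]2(C)CC=CC(C)(C)[C@@H]12 | intermediate
9 | cis-fused 4,4,8α,10β-tetramethyldecalin-6,9-dione (5β-H) | O=C1C[C@@H](C)C(=O)[C@@]2(C)CCCC(C)(C)[C@@H]12 | intermediate
10 | 11,12,13,14,15,16-hexanorlabdane-6,9-dione (5α-H, 8α-CH3) | O=C1C[C@@H](C)C(=O)[C@@]2(C)CCCC(C)(C)[C@H]12 | intermediate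
11 | 6β-hydroxy-11,12,13,14,15,16-hexanorlabdan-9-one | O[C@@H]1C[C@@H](C)C(=O)[C@@]2(C)CCCC(C)(C)[C@H]12 | intermediate
12 | 12,13,14,15,16-pentanorlabd-9(11)-en-6β-ol | O[C@@H]1C[C@@H](C)C(=C)[C@@]2(C)CCCC(C)(C)[C@H]12 | intermediate
13 | 12,13,14,15,16-pentanorlabd-9(11)-en-6-one | O=C1C[C@@H](C)C(=C)[C@@]2(C)CCCC(C)(C)[C@H]12 | intermediate
14 | 12,13,14,15,16-pentanorlabd-9(11)-en-6α-ol | O[C@H]1C[C@@H](C)C(=C)[C@@]2(C)CCCC(C)(C)[C@H]12 | intermediate
15 | 9α,11-epoxy-12,13,14,15,16-pentanorlabdan-6α-ol | O[C@H]1C[C@@H](C)[C@]3(CO3)[C@@]2(C)CCCC(C)(C)[C@H]12 | intermediate
16 | 13,14,15,16-tetranorlabd-11-ene-6α,9α-diol | O[C@H]1C[C@@H](C)[C@](O)(C=C)[C@@]2(C)CCCC(C)(C)[C@H]12 | intermediate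
17 | 9α-hydroxy-13,14,15,16-tetranorlabd-11-en-6α-yl acetate | CC(=O)O[C@H]1C[C@@H](C)[C@](O)(C=C)[C@@]2(C)CCCC(C)(C)[C@H]12 | intermediate
18 | 3-bromofuran-2(5H)-one | O=C1OCC=C1Br | starting material
19 | 12-(9-borabicyclo[3.3.1]nonan-9-yl)-9α-hydroxy-13,14,15,16-tetranorlabdan-6α-yl acetate | CC(=O)O[C@H]1C[C@@H](C)[C@](O)(CCB3C4CCCC3CCC4)[C@@]2(C)CCCC(C)(C)[C@H]12 | intermediate (not isolated)
20 | 6α-acetoxy-9α-hydroxylabd-13-en-16,15-olide (8α-CH3) | CC(=O)O[C@H]1C[C@@H](C)[C@](O)(CCC2=CCOC2=O)[C@@]2(C)CCCC(C)(C)[C@H]12 | target

## Step count and least certain steps

Total step count: 15. Longest linear sequence: 15 steps (1 to 20); 4 and 18 enter as commercial materials.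

**Step 2 (key step).** The most likely failure is a cycloaddition too slow at temperatures that permit high enantioselection, because the Z-methyl group of 3 disfavours the s-cis conformer. Protodesilylation of the diene by the acidic catalyst would compete, leading to low conversion or eroded enantioselectivity. The fallback takes absolute configuration from a resolution instead of the catalyst.
- It sets out from 3 and 4: an achiral Lewis acid (BF3·OEt2, CH2Cl2, −40 °C) should give 5 together with the mirror-image adduct F1.
- Luche reduction (NaBH4, CeCl3·7H2O, MeOH, −78 °C) at the accessible C6 carbonyl gives the 6α-hydroxy enone F2 and its mirror image F3. The 6α assignment assumes hydride delivery to the convex β face; either epimer serves.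
- Esterification with (S)-2-methoxy-2-phenylacetic acid (DCC, DMAP) gives the diastereomeric esters F4 (from F2) and F5 (from F3), separated by chromatography or crystallisation.
- Methanolysis of F4 (K2CO3, MeOH, 0 °C) returns F2, and Dess–Martin oxidation comes back to the route at 5 as a single enantiomer.

**Step 4.** The risk is proton transfer between the cesium enolate and the α-positions of the dione before sulfonylation. That would scramble the enolate, so that sulfonylation occurs at the C6 oxygen or the C2 enolate is simply protonated. The fallback uses hydrazone chemistry and sets out from 6.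
- HF·pyridine in MeCN gives the cis-fused 2,6,9-trione F6.
- One equivalent of TsNHNH2 (EtOH, rt) should condense at C2, the only carbonyl without α-branching, to give the tosylhydrazone F7.
- Catecholborane (CHCl3, 0 °C), then NaOAc·3H2O at reflux, reduces the hydrazone to the methylene group and comes back at 9.

**Step 12.** The risk is attack on the wrong face: two 1,3-diaxial hydrogens on the α face are set against one adjacent axial methyl group on the β face, and the discrimination may be smaller than expected or reversed. The fallback delivers oxygen anti to the electrophile and so gives the complementary facial outcome; it is the remedy if the peracid prefers the β face.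
- It sets out from 14: NBS in THF/H2O (0 °C) forms the bromonium ion on the preferred face, and water enters C9 from the other to give the bromohydrin F8.
- K2CO3 in MeOH closes F8 and comes back at 15.

**Step 13.** The risk is decomposition of the thermally labile ylide before it can open the neopentyl-type epoxide CH2, leaving 15 unchanged. The fallback uses a stable carbanion and a separate elimination, and sets out from 15.
- (Phenylselanyl)methyllithium (from bis(phenylselanyl)methane and n-BuLi, THF, −78 → 0 °C) opens the epoxide at C11 to give the γ-hydroxy selenide F9.
- H2O2 and pyridine (THF, 0 °C → rt) oxidise the selenide, and syn-elimination of the selenoxide towards C11 comes back at 16.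

**Step 15.** The risks are slow transmetalation of a hindered, oxygen-coordinated borane and base-induced decomposition of 18 in the aqueous phosphate medium. The fallback couples under neutral conditions through an organozinc and sets out from 17.
- 9-BBN, then NaBO3·4H2O, gives the primary alcohol F10.
- I2, PPh3 and imidazole give the iodide F11.
- Activated zinc dust with LiCl in THF gives the alkylzinc iodide F12.
- Negishi coupling with 18 (Pd(PPh3)4, THF/DMA, rt) comes back at 20.

## Further compounds

F1 | step 2 | mirror image of adduct 5 | O=C1C=C(C)C(=O)[C@]2(C)CC(O[Si](C)(C)C(C)(C)C)=CC(C)(C)[C@H]12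
F2 | step 2 | cis-fused 6α-hydroxy enone from 5 (2-silyloxy-6α-hydroxy-4,4,8,10-tetramethyl-octalin-2,7-dien-9-one) | O[C@H]1C=C(C)C(=O)[C@@]2(C)CC(O[Si](C)(C)C(C)(C)C)=CC(C)(C)[C@@H]12
F3 | step 2 | mirror image of F2 | O[C@@H]1C=C(C)C(=O)[C@]2(C)CC(O[Si](C)(C)C(C)(C)C)=CC(C)(C)[C@H]12
F4 | step 2 | (S)-2-methoxy-2-phenylacetate of F2 | CO[C@@H](c1ccccc1)C(=O)O[C@H]1C=C(C)C(=O)[C@@]2(C)CC(O[Si](C)(C)C(C)(C)C)=CC(C)(C)[C@@H]12
F5 | step 2 | (S)-2-methoxy-2-phenylacetate of F3 | CO[C@@H](c1ccccc1)C(=O)O[C@@H]1C=C(C)C(=O)[C@]2(C)CC(O[Si](C)(C)C(C)(C)C)=CC(C)(C)[C@H]12
F6 | step 4 | cis-fused 4,4,8α,10β-tetramethyldecalin-2,6,9-trione (5β-H) | O=C1C[C@@H](C)C(=O)[C@@]2(C)CC(=O)CC(C)(C)[C@@H]12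
F7 | step 4 | C2 tosylhydrazone of F6 | O=C1C[C@@H](C)C(=O)[C@@]2(C)CC(=NNS(=O)(=O)c3ccc(C)cc3)CC(C)(C)[C@@H]12
F8 | step 12 | 11-bromo-12,13,14,15,16-pentanorlabdane-6α,9α-diol | O[C@H]1C[C@@H](C)[C@](O)(CBr)[C@@]2(C)CCCC(C)(C)[C@H]12
F9 | step 13 | 12-(phenylselanyl)-13,14,15,16-tetranorlabdane-6α,9α-diol | O[C@H]1C[C@@H](C)[C@](O)(CC[Se]c3ccccc3)[C@@]2(C)CCCC(C)(C)[C@H]12
F10 | step 15 | 9α,12-dihydroxy-13,14,15,16-tetranorlabdan-6α-yl acetate | CC(=O)O[C@H]1C[C@@H](C)[C@](O)(CCO)[C@@]2(C)CCCC(C)(C)[C@H]12
F11 | step 15 | 9α-hydroxy-12-iodo-13,14,15,16-tetranorlabdan-6α-yl acetate | CC(=O)O[C@H]1C[C@@H](C)[C@](O)(CCI)[C@@]2(C)CCCC(C)(C)[C@H]12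
F12 | step 15 | (6α-acetoxy-9α-hydroxy-13,14,15,16-tetranorlabdan-12-yl)zinc iodide | CC(=O)O[C@H]1C[C@@H](C)[C@](O)(CC[Zn]I)[C@@]2(C)CCCC(C)(C)[C@H]12
A1 | alternative 1 | 13,14,15,16-tetranorlabd-8-en-12-yl pivalate | C1CC(C)=C(CCOC(=O)C(C)(C)C)[C@@]2(C)CCCC(C)(C)[C@H]12
A2 | alternative 1 | (3Z,7E)-4,8,12-trimethyl-3-(trimethylsilyl)trideca-3,7,11-trien-1-yl pivalate | CC(C)=CCC/C(C)=C/CC/C(C)=C(\[Si](C)(C)C)CCOC(=O)C(C)(C)C
A3 | alternative 2 | 6α-acetoxy-14,15-dinorlabdan-16,9α-olide (8α-methyl) | CC(=O)O[C@H]1C[C@@H](C)[C@](OC3=O)(CCC3)[C@@]2(C)CCCC(C)(C)[C@H]12
A4 | alternative 2 | 6α-acetoxy-14,15-dinorlabd-8-en-16-oic acid | CC(=O)O[C@H]1CC(C)=C(CCCC(=O)O)[C@@]2(C)CCCC(C)(C)[C@H]12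
A5 | alternative 3 | 6α,9α-epidioxy-13,14,15,16-tetranorlabd-7-en-12-yl tert-butyldimethylsilyl ether | O3[C@H]1C=C(C)[C@](O3)(CCO[Si](C)(C)C(C)(C)C)[C@@]2(C)CCCC(C)(C)[C@H]12
A6 | alternative 3 | 12-(tert-butyldimethylsilyloxy)-13,14,15,16-tetranorlabda-6,8-diene | C1=CC(C)=C(CCO[Si](C)(C)C(C)(C)C)[C@@]2(C)CCCC(C)(C)[C@H]12
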